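**Plan**

- Unit A (primed locants) is the half ending in the methyl ester, unit B the half with the butenolide; labdane numbering throughout. Retrosynthesis cuts C15'–C14' (allylboration, C15' oxidised afterwards), then in unit B C12–C15' (anti SN2' on a 14-acetoxy 12(13)-en-16,15-olide) and C12=C13 (aldol–elimination), and in unit A C12'–C13' (Morita–Baylis–Hillman), so both halves come from one C12 aldehyde, 24.
- What makes the key step possible: each half holds the same trans-decalin (ring A = C1–C5, C10; ring B = C5–C10) with the C3 hydroxyl beside quaternary C4 (C18 methyl, axial C19 hydroxymethyl) and the C8=C17 exocyclic methylene. This is the fold of one chain carrying a C3–C4 epoxide, C5=C10 and C8=C9 alkenes and CH2SiMe3 on C8; the cyclisation makes C4–C5 and C10–C9.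
- Forward: the chain is built linearly from geranyl acetate (steps 1–11), rings A and B close together in step 12, the decalin is trimmed to 24 (steps 13–16). 24 is divided into the unit A allylboronate 29 and the unit B aldehyde 41; the halves are joined in step 28, then C15' is oxidised and the diols released.
- Stereochemistry: C3 and C4 from Sharpless epoxidation of a Z allylic alcohol; C5, C10, C9 from the chair–chair fold; C12 by transfer from C14 of (S)-3-hydroxybutyrolactone; the C12'=C13' geometry from the chair transition state of the allylboration.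

Key step: step 12

Assumption: centres that are later excised or made planar (the epoxide carbon of 2–8, the carbinol carbons of 26 and 32, the boron-bearing C12' of 29, the C15' carbinol of 42) are carried as epimer mixtures.

**Route**

Step 1
Reactants: 1 geranyl acetate
Product: 2 6,7-epoxygeranyl acetate
Conditions: mCPBA, CH2Cl2, 0 °C
Reagents that add atoms: 3-chloroperbenzoic acid, O=C(OO)c1cccc(Cl)c1
Why: Prilezhaev epoxidation takes the electron-rich 6,7-alkene because the 2,3-alkene is deactivated by the allylic acetate; the epoxide only masks the future C3 aldehyde.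

Step 2
Reactants: 2 6,7-epoxygeranyl acetate
Product: 3 6,7-epoxygeraniol
Conditions: K2CO3 (cat.), MeOH, rt
Reagents that add atoms: none
Why: Base-catalysed transesterification removes the acetate, and the trisubstituted epoxide is inert to methoxide at room temperature.

Step 3
Reactants: 3 6,7-epoxygeraniol
Product: 5 6,7-epoxygeranyl bromide, via 6,7-epoxygeranyl methanesulfonate 4 (not isolated)
Conditions: MsCl, Et3N, THF, −40 °C; then LiBr, −40 → 0 °C
Reagents that add atoms: lithium bromide, [Li+].[Br-]
Why: Mesylation and SN2 displacement by bromide at the primary allylic carbon below 0 °C should give the bromide without allylic transposition or epoxide opening.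

Step 4
Reactants: 5 6,7-epoxygeranyl bromide; 6 propargyl bromide
Product: 8 2,2-dimethyl-3-[(3E)-3-methyloct-3-en-7-yn-1-yl]oxirane, via 1,3-dilithiopropyne 7 (not isolated)
Conditions: 6, n-BuLi (2 equiv), TMEDA, Et2O, −78 °C; then 5, −78 → −20 °C; H2O
Reagents that add atoms: none
Why: SN2 alkylation of the propargyl dianion at its sp3 carbon installs C7–C9 as a terminal alkyne with the E alkene retained; the hindered epoxide does not react with organolithiums at −78 °C.

Step 5
Reactants: 8 epoxy enyne
Product: 9 (4E)-4-methylnon-4-en-8-ynal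
Conditions: H5IO6, THF/Et2O, 0 °C
Reagents that add atoms: none
Why: Periodic acid opens the epoxide to the glycol and cleaves it (Malaprade cleavage), releasing the C3 aldehyde and acetone without touching alkene or alkyne.

Step 6
Reactants: 9 enynal; 10 ethyl 2-[bis(2,2,2-trifluoroethoxy)phosphoryl]propanoate
Product: 11 ethyl (2Z,6E)-2,6-dimethylundeca-2,6-dien-10-ynoate
Conditions: 10, KN(SiMe3)2, 18-crown-6, THF, −78 °C; then 9
Reagents that add atoms: none
Why: Still–Gennari olefination: the electron-poor phosphonate under dissociating conditions collapses kinetically to the Z enoate, which puts the ester carbon (future C19) cis to the chain.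

Step 7
Reactants: 11 Z enoate
Product: 12 (2Z,6E)-2,6-dimethylundeca-2,6-dien-10-yn-1-ol
Conditions: iBu2AlH, CH2Cl2, −78 °C
Reagents that add atoms: none
Why: Hydride 1,2-reduction of the enoate gives the allylic alcohol with the Z geometry kept.

Step 8
Reactants: 12 Z allylic alcohol
Product: 13 [(2S,3R)-2-methyl-3-[(3E)-3-methyloct-3-en-7-yn-1-yl]oxiran-2-yl]methanol
Conditions: Ti(OiPr)4, L-(+)-diethyl tartrate, t-BuOOH, 4 Å MS, CH2Cl2, −20 °C
Reagents that add atoms: tert-butyl hydroperoxide, CC(C)(C)OO
Why: Sharpless asymmetric epoxidation oxidises only the alkene bound through the allylic hydroxyl, and L-(+)-tartrate should deliver oxygen to the face that gives the (2S,3R)-epoxide (future 3R and, after inversion, 4R).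

Step 9
Reactants: 13 epoxy alcohol
Product: 14 tert-butyldimethylsilyl ether of 13
Conditions: TBSCl, imidazole, DMF, 0 °C → rt
Reagents that add atoms: tert-butyldimethylsilyl chloride, CC(C)(C)[Si](C)(C)Cl
Why: Imidazole-promoted silylation gives the non-participating C19 ether needed in step 12.

Step 10
Reactants: 14 silyl ether; 15 (trimethylsilyl)methylmagnesium chloride; 16 ethylene oxide
Product: 18 epoxy diene allylsilane with free C12 hydroxyl, via alkenylcopper 17 (not isolated)
Conditions: 15, CuBr·SMe2, Et2O/Me2S, −45 °C; 14, −25 → −10 °C; then 1-hexynyllithium, HMPA, 16, −40 → −15 °C; H2O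
Reagents that add atoms: none
Why: Syn carbocupration puts CH2SiMe3 on C8 and copper on C9, and the alkenylcopper (as the mixed alkynyl cuprate) opens ethylene oxide with retention, fixing C17 cis to C11; the trisubstituted epoxide should be too hindered to react at these temperatures.

Step 11
Reactants: 18 homoallylic alcohol
Product: 19 cyclisation precursor (C19 silyl ether, C12 pivalate)
Conditions: PivCl, pyridine, DMAP (cat.), CH2Cl2, 0 °C
Reagents that add atoms: pivaloyl chloride, CC(C)(C)C(=O)Cl
Why: DMAP-catalysed acylation gives an ester whose oxygen is too weakly nucleophilic to trap the C8 cation in step 12.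

Step 12
Reactants: 19 cyclisation precursor
Product: 20 (3R,4R,5S,9R,10S)-19-(tert-butyldimethylsilyloxy)-3-hydroxy-13,14,15,16-tetranorlabd-8(17)-en-12-yl pivalate
Conditions: MeAlCl2 (2.5 equiv), CH2Cl2, −94 → −78 °C; then Et3N, MeOH/H2O
Reagents that add atoms: none
Why: Epoxide-initiated cation–olefin bicyclisation with an allylsilane terminator (closest known type: MeAlCl2-promoted epoxy-polyene cyclisation): aluminium binds the epoxide oxygen, the C5=C10 alkene opens C4–O from the rear (C4–C5), the C10 cation is taken by C9 of the allylsilane (C10–C9) and the β-silyl cation at C8 loses Me3Si to chloride, which can only leave the C8=C17 methylene. Ring A closes 6-endo with respect to both the epoxide and the C5=C10 alkene and ring B closes 6-endo-trig onto C8=C9, both in one chair–chair fold. C3 keeps the epoxide configuration and becomes the equatorial hydroxyl, while C4 is inverted so that the CH2OTBS group cis to the chain becomes axial C19 and the methyl equatorial C18. Anti addition across the E C5=C10 alkene gives the trans fusion (H5 anti to C20), and the C8=C9 geometry (C7 trans to C11) puts C11 equatorial with H9 anti to C20. The step needs opening at tertiary C4 and complete double closure, and these are secured by the tertiary centre, the non-participating silyl ether at C19, the poorly nucleophilic pivalate at C12 and the strongly nucleophilic allylsilane.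

Step 13
Reactants: 20 silyl ether
Product: 21 3,19-diol pivalate
Conditions: Bu4NF, THF, rt
Reagents that add atoms: none
Why: Fluoride-induced desilylation frees the C19 hydroxyl and leaves the pivalate and alkene untouched.

Step 14
Reactants: 21 diol
Product: 22 3,19-O-isopropylidene pivalate
Conditions: 2,2-dimethoxypropane, PPTS (cat.), CH2Cl2, rt
Reagents that add atoms: 2,2-dimethoxypropane, COC(C)(C)OC
Why: Acid-catalysed transketalisation closes the 1,3-dioxane across the equatorial C3 hydroxyl and the axial C19 hydroxymethyl, which are gauche.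

Step 15
Reactants: 22 acetonide pivalate
Product: 23 3,19-O-isopropylidene C12 alcohol
Conditions: iBu2AlH, CH2Cl2, −78 °C
Reagents that add atoms: none
Why: Reductive ester cleavage releases the C12 alcohol under conditions to which the acetonide is stable.

Step 16
Reactants: 23 alcohol
Product: 24 3,19-O-isopropylidene C12 aldehyde
Conditions: Dess–Martin periodinane, NaHCO3, CH2Cl2, 0 °C → rt
Reagents that add atoms: none
Why: Dess–Martin oxidation gives the aldehyde under buffered conditions that spare the acetonide and the exocyclic alkene.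

Step 17
Reactants: 24 aldehyde; 25 methyl acrylate
Product: 26 Morita–Baylis–Hillman adduct (methyl 3-hydroxy-2-methylidene-4-decalinylbutanoate)
Conditions: 25 (excess), DABCO, MeOH, rt, several days
Reagents that add atoms: none
Why: Morita–Baylis–Hillman reaction: the DABCO–acrylate zwitterion adds to the unhindered aldehyde and the amine is expelled, forming C12'–C13'.

Step 18
Reactants: 26 adduct
Product: 28 primary allylic acetate, methyl (E)-2-(acetoxymethyl)-4-decalinylbut-2-enoate, via branched acetate 27 (not isolated)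
Conditions: Ac2O, pyridine, DMAP (cat.), CH2Cl2, 0 °C; then DABCO (cat.), THF, 65 °C
Reagents that add atoms: acetic anhydride, CC(=O)OC(C)=O
Why: Acetylation followed by amine-mediated allylic transposition (two SN2' events through the allylammonium acetate) gives the thermodynamically preferred conjugated primary acetate.

Step 19
Reactants: 28 primary acetate
Product: 29 unit A allylboronate, methyl 2-methylidene-3-(pinacolboryl)-4-decalinylbutanoate
Conditions: B2pin2, CuCl (10 mol%), Xantphos (10 mol%), NaOtBu (20 mol%), THF, 0 °C → rt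
Reagents that add atoms: bis(pinacolato)diboron, CC1(C)OB(OC1(C)C)B1OC(C)(C)C(C)(C)O1
Why: Copper-catalysed allylic borylation: boryl–copper adds to the enoate β-carbon C12' and the copper enolate expels acetate (formal SN2'), giving the α-substituted 2-(methoxycarbonyl)allylboronate.

Step 20
Reactants: 30 (S)-3-hydroxy-γ-butyrolactone
Product: 31 (S)-4-(tert-butyldimethylsilyloxy)oxolan-2-one
Conditions: TBSCl, imidazole, DMF, rt
Reagents that add atoms: tert-butyldimethylsilyl chloride, CC(C)(C)[Si](C)(C)Cl
Why: Silylation gives a C14 oxygen substituent that is a poor leaving group and should survive enolate formation at −78 °C.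

Step 21
Reactants: 24 aldehyde; 31 silyloxy lactone
Product: 32 aldol adduct (3,4-trans lactone, C12 carbinol)
Conditions: LiN(iPr)2, THF, −78 °C; then 24; AcOH quench at −78 °C
Reagents that add atoms: none
Why: Aldol addition of the lithium lactone enolate, which reacts anti to the silyloxy group, forms C12–C13.

Step 22
Reactants: 32 aldol adduct
Product: 34 14-O-TBS-3,19-O-isopropylidene-andrographolide (12E), via mesylate 33 (not isolated)
Conditions: MsCl, Et3N, CH2Cl2, 0 °C; then DBU, 0 °C → rt
Reagents that add atoms: none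
Why: Mesylation and E1cB elimination: the C13 enolate expels mesylate in preference to the poorer ring silyloxy group, and the E isomer (C11 anti to the lactone carbonyl) should predominate, any Z isomer being removed by chromatography.

Step 23
Reactants: 34 silyl ether
Product: 35 3,19-O-isopropylidene-andrographolide (12E,14S)
Conditions: HF·pyridine, pyridine, THF, 0 °C → rt
Reagents that add atoms: none
Why: Buffered fluoride desilylation frees the C14 hydroxyl without cleaving the acetonide.

Step 24
Reactants: 35 allylic alcohol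
Product: 36 14-O-acetyl-3,19-O-isopropylidene-andrographolide
Conditions: Ac2O, pyridine, DMAP (cat.), CH2Cl2, 0 °C
Reagents that add atoms: acetic anhydride, CC(=O)OC(C)=O
Why: DMAP-catalysed acetylation turns the C14 oxygen into the leaving group for step 25.

Step 25
Reactants: 36 allylic acetate; 37 (chloromethyl)(isopropoxy)dimethylsilane
Product: 39 (12S)-12-[(isopropoxydimethylsilyl)methyl]-14-deoxy-3,19-O-isopropylidene-andrographolide, via Grignard reagent 38 (not isolated)
Conditions: 37, Mg, THF, rt; then CuBr·SMe2 (10 mol%), 36, THF, −78 °C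
Reagents that add atoms: none
Why: Copper-catalysed SN2' substitution of the Morita–Baylis–Hillman-type acetate: the copper reagent attacks exocyclic C12 on the ring face opposite the C14 acetate and the double bond moves into the ring, so the E alkene with 14S should give 12S.

Step 26
Reactants: 39 alkoxysilane
Product: 40 (12S)-12-(hydroxymethyl) butenolide
Conditions: H2O2 (30%), KF, KHCO3, THF/MeOH, rt
Reagents that add atoms: hydrogen peroxide, OO
Why: Tamao oxidation converts the C–Si bond into C–OH with retention, unmasking the hydroxymethyl group (C15') under mild conditions.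

Step 27
Reactants: 40 alcohol
Product: 41 unit B aldehyde (12S)
Conditions: Dess–Martin periodinane, NaHCO3, CH2Cl2, 0 °C; used at once
Reagents that add atoms: none
Why: Dess–Martin oxidation is base-free and fast at 0 °C, so the enolisable C12 centre of the α-branched aldehyde should not epimerise.

Step 28
Reactants: 41 unit B aldehyde; 29 unit A allylboronate
Product: 42 bis-acetonide C15' alcohol (E enoate)
Conditions: toluene, 4 Å MS, rt → 50 °C; then aq. NaHCO3
Reagents that add atoms: none
Why: Allylboration through a closed chair transition state: C15' bonds to the CH2 terminus C14', and the C12' substituent sits axial to avoid the pinacol ring and A(1,2) strain with the ester, which places C11' cis to C14' and trans to CO2Me; the neutral conditions should spare C12.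

Step 29
Reactants: 42 alcohol
Product: 43 bis-acetonide C15' ketone
Conditions: Dess–Martin periodinane, NaHCO3, CH2Cl2, 0 °C
Reagents that add atoms: none
Why: Dess–Martin oxidation of the crude homoallylic alcohol gives the ketone without base, avoiding enolisation toward C12 or C14' and forestalling lactonisation onto the ester.

Step 30
Reactants: 43 protected ketone
Product: 44 target CNP0330094.1
Conditions: AcOH/H2O (7:3), rt
Reagents that add atoms: none
Why: Acid-catalysed acetal hydrolysis removes both acetonides under conditions in which the ketone α-centre, the β,γ-unsaturated ketone and the exocyclic alkenes should persist.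

**Compound list**

1 | geranyl acetate | CC(C)=CCC/C(C)=C/COC(C)=O | starting material
2 | 6,7-epoxygeranyl acetate | CC1(C)OC1CC/C(C)=C/COC(C)=O | intermediate
3 | 6,7-epoxygeraniol | CC1(C)OC1CC/C(C)=C/CO | intermediate
4 | 6,7-epoxygeranyl methanesulfonate | CC1(C)OC1CC/C(C)=C/COS(C)(=O)=O | intermediate
5 | 6,7-epoxygeranyl bromide | CC1(C)OC1CC/C(C)=C/CBr | intermediate
6 | propargyl bromide | C#CCBr | starting material
7 | 1,3-dilithiopropyne | [Li]CC#C[Li] | intermediate
8 | 2,2-dimethyl-3-[(3E)-3-methyloct-3-en-7-yn-1-yl]oxirane | CC1(C)OC1CC/C(C)=C/CCC#C | intermediate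
9 | (4E)-4-methylnon-4-en-8-ynal | O=CCC/C(C)=C/CCC#C | intermediate
10 | ethyl 2-[bis(2,2,2-trifluoroethoxy)phosphoryl]propanoate | CCOC(=O)C(C)P(=O)(OCC(F)(F)F)OCC(F)(F)F | starting material
11 | ethyl (2Z,6E)-2,6-dimethylundeca-2,6-dien-10-ynoate | CCOC(=O)/C(C)=C\CC/C(C)=C/CCC#C | intermediate
12 | (2Z,6E)-2,6-dimethylundeca-2,6-dien-10-yn-1-ol | OC/C(C)=C\CC/C(C)=C/CCC#C | intermediate
13 | [(2S,3R)-2-methyl-3-[(3E)-3-methyloct-3-en-7-yn-1-yl]oxiran-2-yl]methanol | C[C@@]1(CO)O[C@@H]1CC/C(C)=C/CCC#C | intermediate
14 | tert-butyldimethylsilyl ether of 13 | C[C@@]1(CO[Si](C)(C)C(C)(C)C)O[C@@H]1CC/C(C)=C/CCC#C | intermediate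
15 | (trimethylsilyl)methylmagnesium chloride | C[Si](C)(C)C[Mg]Cl | starting material
16 | ethylene oxide | C1CO1 | starting material
17 | alkenylcopper (Cu on C9, cis to CH2SiMe3 on C8) | C[C@@]1(CO[Si](C)(C)C(C)(C)C)O[C@@H]1CC/C(C)=C/CC/C(C[Si](C)(C)C)=C/[Cu] | intermediate
18 | epoxy diene allylsilane, C12 alcohol | C[C@@]1(CO[Si](C)(C)C(C)(C)C)O[C@@H]1CC/C(C)=C/CC/C(C[Si](C)(C)C)=C/CCO | intermediate
19 | epoxy diene allylsilane, C12 pivalate (cyclisation precursor) | C[C@@]1(CO[Si](C)(C)C(C)(C)C)O[C@@H]1CC/C(C)=C/CC/C(C[Si](C)(C)C)=C/CCOC(=O)C(C)(C)C | intermediate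
20 | (3R,4R,5S,9R,10S)-19-(TBS-oxy)-3-hydroxy-13,14,15,16-tetranorlabd-8(17)-en-12-yl pivalate | C=C1CC[C@@H]2[C@](C)(CO[Si](C)(C)C(C)(C)C)[C@H](O)CC[C@@]2(C)[C@@H]1CCOC(=O)C(C)(C)C | intermediate
21 | 3,19-dihydroxy decalin C12 pivalate | C=C1CC[C@@H]2[C@](C)(CO)[C@H](O)CC[C@@]2(C)[C@@H]1CCOC(=O)C(C)(C)C | intermediate
22 | 3,19-O-isopropylidene decalin C12 pivalate | C=C1CC[C@@H]2[C@]3(C)COC(C)(C)O[C@@H]3CC[C@@]2(C)[C@@H]1CCOC(=O)C(C)(C)C | intermediate
23 | 3,19-O-isopropylidene decalin C12 alcohol | C=C1CC[C@@H]2[C@]3(C)COC(C)(C)O[C@@H]3CC[C@@]2(C)[C@@H]1CCO | intermediate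
24 | 3,19-O-isopropylidene decalin C12 aldehyde | C=C1CC[C@@H]2[C@]3(C)COC(C)(C)O[C@@H]3CC[C@@]2(C)[C@@H]1CC=O | intermediate
25 | methyl acrylate | C=CC(=O)OC | starting material
26 | Morita–Baylis–Hillman adduct of 24 (C12' epimers) | C=C1CC[C@@H]2[C@]3(C)COC(C)(C)O[C@@H]3CC[C@@]2(C)[C@@H]1CC(O)C(=C)C(=O)OC | intermediate
27 | branched acetate of 26 | C=C1CC[C@@H]2[C@]3(C)COC(C)(C)O[C@@H]3CC[C@@]2(C)[C@@H]1CC(OC(C)=O)C(=C)C(=O)OC | intermediate
28 | methyl (E)-2-(acetoxymethyl)-4-decalinylbut-2-enoate | C=C1CC[C@@H]2[C@]3(C)COC(C)(C)O[C@@H]3CC[C@@]2(C)[C@@H]1C/C=C(\COC(C)=O)C(=O)OC | intermediate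
29 | unit A allylboronate (C12' epimers) | C=C1CC[C@@H]2[C@]3(C)COC(C)(C)O[C@@H]3CC[C@@]2(C)[C@@H]1CC(B1OC(C)(C)C(C)(C)O1)C(=C)C(=O)OC | intermediate
30 | (S)-3-hydroxy-γ-butyrolactone [(4S)-4-hydroxyoxolan-2-one] | O=C1C[C@H](O)CO1 | starting material
31 | (S)-4-(tert-butyldimethylsilyloxy)oxolan-2-one | O=C1C[C@H](O[Si](C)(C)C(C)(C)C)CO1 | intermediate
32 | aldol adduct, 3,4-trans lactone (C12 carbinol epimers) | C=C1CC[C@@H]2[C@]3(C)COC(C)(C)O[C@@H]3CC[C@@]2(C)[C@@H]1CC(O)[C@@H]1C(=O)OC[C@H]1O[Si](C)(C)C(C)(C)C | intermediate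
33 | C12 mesylate of 32 | C=C1CC[C@@H]2[C@]3(C)COC(C)(C)O[C@@H]3CC[C@@]2(C)[C@@H]1CC(OS(C)(=O)=O)[C@@H]1C(=O)OC[C@H]1O[Si](C)(C)C(C)(C)C | intermediate
34 | 14-O-TBS-3,19-O-isopropylidene-andrographolide | C=C1CC[C@@H]2[C@]3(C)COC(C)(C)O[C@@H]3CC[C@@]2(C)[C@@H]1C/C=C1/C(=O)OC[C@H]1O[Si](C)(C)C(C)(C)C | intermediate
35 | 3,19-O-isopropylidene-andrographolide | C=C1CC[C@@H]2[C@]3(C)COC(C)(C)O[C@@H]3CC[C@@]2(C)[C@@H]1C/C=C1/C(=O)OC[C@H]1O | intermediate
36 | 14-O-acetyl-3,19-O-isopropylidene-andrographolide | C=C1CC[C@@H]2[C@]3(C)COC(C)(C)O[C@@H]3CC[C@@]2(C)[C@@H]1C/C=C1/C(=O)OC[C@H]1OC(C)=O | intermediate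
37 | (chloromethyl)(isopropoxy)dimethylsilane | CC(C)O[Si](C)(C)CCl | starting material
38 | [(isopropoxy)dimethylsilyl]methylmagnesium chloride | CC(C)O[Si](C)(C)C[Mg]Cl | intermediate
39 | (12S)-12-[(isopropoxydimethylsilyl)methyl] butenolide | C=C1CC[C@@H]2[C@]3(C)COC(C)(C)O[C@@H]3CC[C@@]2(C)[C@@H]1C[C@H](C[Si](C)(C)OC(C)C)C1=CCOC1=O | intermediate
40 | (12S)-12-(hydroxymethyl) butenolide | C=C1CC[C@@H]2[C@]3(C)COC(C)(C)O[C@@H]3CC[C@@]2(C)[C@@H]1C[C@H](CO)C1=CCOC1=O | intermediate
41 | unit B aldehyde (12S) | C=C1CC[C@@H]2[C@]3(C)COC(C)(C)O[C@@H]3CC[C@@]2(C)[C@@H]1C[C@H](C=O)C1=CCOC1=O | intermediate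
42 | bis-acetonide C15' alcohol (C15' epimers) | C=C1CC[C@@H]2[C@]3(C)COC(C)(C)O[C@@H]3CC[C@@]2(C)[C@@H]1C/C=C(\CC(O)[C@@H](C[C@@H]1C(=C)CC[C@@H]2[C@]3(C)COC(C)(C)O[C@@H]3CC[C@]21C)C1=CCOC1=O)C(=O)OC | intermediate
43 | bis-acetonide C15' ketone | C=C1CC[C@@H]2[C@]3(C)COC(C)(C)O[C@@H]3CC[C@@]2(C)[C@@H]1C/C=C(\CC(=O)[C@@H](C[C@@H]1C(=C)CC[C@@H]2[C@]3(C)COC(C)(C)O[C@@H]3CC[C@]21C)C1=CCOC1=O)C(=O)OC | intermediate
44 | CNP0330094.1 | C=C1CC[C@@H]2[C@](C)(CO)[C@H](O)CC[C@@]2(C)[C@@H]1C/C=C(\CC(=O)[C@@H](C[C@@H]1C(=C)CC[C@@H]2[C@](C)(CO)[C@H](O)CC[C@]21C)C1=CCOC1=O)C(=O)OC | target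

**Step count and risks**

Total: 30 steps. Longest linear sequence: 26 steps (1–16, 21–30).

The cyclisation of step 12 is an established reaction type for this oxygenation pattern and is expected to cost material rather than to fail; the three steps judged most likely to fail are 28, 19 and 10.

1. Step 28. The hindered, electron-poor allylboronate may add too slowly, so that the aldehyde enolises at C12 on prolonged warming, or the γ-hydroxy ester may lactonise. The fallback sets out from 41 and 24 and rejoins at 42. Barbier allylation of 41 with methyl 2-(bromomethyl)acrylate and indium powder in THF/H2O at room temperature gives the 2-methylidene-4-hydroxy ester F1 (no γ-substituent, so one regioisomer). Wittig methylenation of 24 (Ph3P=CH2, THF, 0 °C) gives the allyl decalin F2. Cross-metathesis of F1 with F2 (second-generation Hoveyda–Grubbs catalyst, CH2Cl2, 40 °C) then forms the trisubstituted E enoate 42.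

2. Step 19. Boryl–copper may substitute directly at the CH2OAc carbon (giving the γ-substituted primary boronate, which would allylate with the wrong regiochemistry), or borylate the acrylate of the product a second time. The fallback sets out from 40 and 27 and rejoins at 43, with 27 isolated after the acetylation of step 18. Alcohol 40 is converted into the iodide F3 (PPh3, I2, imidazole, CH2Cl2) and then the nitro compound F4 (NaNO2, phloroglucinol, DMF). The nitronate of F4 (K2CO3, MeCN, rt) displaces the acetate of 27 in an SN2' alkylation to give the E enoate secondary nitro compound F5. A Nef-type conversion (NaNO2, AcOH, DMSO, 35 °C) turns F5 into ketone 43.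

3. Step 10. The trisubstituted epoxide may be opened by magnesium halide or the copper reagent, or the alkenylcopper may not be captured by ethylene oxide in its presence. The fallback sets out from 12 and rejoins at 19, doing the carbocupration before the epoxide exists. Alcohol 12 is protected as the triethylsilyl ether F6 (TESCl, imidazole). Carbocupration and ethylene oxide trapping as in step 10 give the homoallylic alcohol F7, and pivaloylation gives F8. PPTS in MeOH removes the triethylsilyl group to give the Z allylic alcohol F9, which tolerates the allylsilane and pivalate. Sharpless epoxidation as in step 8 gives the epoxy alcohol F10, and silylation (TBSCl, imidazole) gives 19.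

Further compounds
F1 | step 28 | unit B methyl 4-hydroxy-2-methylidene ester (Barbier adduct of 41) | C=C(CC(O)[C@@H](C[C@@H]1C(=C)CC[C@@H]2[C@]3(C)COC(C)(C)O[C@@H]3CC[C@]21C)C1=CCOC1=O)C(=O)OC
F2 | step 28 | 3,19-O-isopropylidene allyl decalin (methylenation product of 24) | C=C1CC[C@@H]2[C@]3(C)COC(C)(C)O[C@@H]3CC[C@@]2(C)[C@@H]1CC=C
F3 | step 19 | (12S)-12-(iodomethyl) butenolide | C=C1CC[C@@H]2[C@]3(C)COC(C)(C)O[C@@H]3CC[C@@]2(C)[C@@H]1C[C@H](CI)C1=CCOC1=O
F4 | step 19 | (12S)-12-(nitromethyl) butenolide | C=C1CC[C@@H]2[C@]3(C)COC(C)(C)O[C@@H]3CC[C@@]2(C)[C@@H]1C[C@H](C[N+](=O)[O-])C1=CCOC1=O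
F5 | step 19 | bis-acetonide C15' nitro compound (E enoate) | C=C1CC[C@@H]2[C@]3(C)COC(C)(C)O[C@@H]3CC[C@@]2(C)[C@@H]1C/C=C(\CC([N+](=O)[O-])[C@@H](C[C@@H]1C(=C)CC[C@@H]2[C@]3(C)COC(C)(C)O[C@@H]3CC[C@]21C)C1=CCOC1=O)C(=O)OC
F6 | step 10 | triethylsilyl ether of 12 | CC[Si](CC)(CC)OC/C(C)=C\CC/C(C)=C/CCC#C
F7 | step 10 | triethylsilyl-protected triene allylsilane, C12 alcohol | CC[Si](CC)(CC)OC/C(C)=C\CC/C(C)=C/CC/C(C[Si](C)(C)C)=C/CCO
F8 | step 10 | triethylsilyl-protected triene allylsilane, C12 pivalate | CC[Si](CC)(CC)OC/C(C)=C\CC/C(C)=C/CC/C(C[Si](C)(C)C)=C/CCOC(=O)C(C)(C)C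
F9 | step 10 | Z allylic alcohol triene allylsilane, C12 pivalate | OC/C(C)=C\CC/C(C)=C/CC/C(C[Si](C)(C)C)=C/CCOC(=O)C(C)(C)C
F10 | step 10 | (2S,3R)-epoxy alcohol diene allylsilane, C12 pivalate | C[C@@]1(CO)O[C@@H]1CC/C(C)=C/CC/C(C[Si](C)(C)C)=C/CCOC(=O)C(C)(C)C
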